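**Retrosynthetic overview**
1. Target 23 ⇐ one-step ring expansion of the 5-7-5 tricycle 20: cleavage of the C1–C5 bond opens the cyclopentane into the ten-membered ring and creates both ring alkenes, the enal and the free CH2OH at once.
2. 20 ⇐ seven-membered ring and cis α-methylene lactone by intramolecular indium Barbier allylation (C6–C7) of aldehyde/allyl bromide 17.
3. 17 ⇐ cyclopentanone 8 (spiro-epoxide by sulfur ylide; allyl bromide by ozonolysis, Morita–Baylis–Hillman reaction and SN2′ bromination; isovalerate placed after opening the γ-lactone).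
4. 8 ⇐ vinyl lactone 3 (chiral pool, carries C8) + cyclopent-2-en-1-one + formaldehyde.
5. Ring order: γ-lactone (chiral pool, later opened) → substituted cyclopentane → seven-membered ring with α-methylene lactone → ten-membered ring by expansion.

Assumption: locants C1–C15 are the germacrane positions the atoms hold in the target (ring C1–C10, C14 = formyl carbon on C10, C15 = hydroxymethyl carbon on C4, C11–C13 = lactone carbons); read this way the target SMILES is the (6S,7R,8S) isomer with a cis-fused lactone and both ring alkenes cis within the ring.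

Step 1
Reactants: 1 (S)-5-(hydroxymethyl)oxolan-2-one
Product: 2 (S)-5-oxooxolane-2-carbaldehyde
Conditions: TEMPO (10 mol%), PhI(OAc)2, CH2Cl2, 23 °C
Reagents that add atoms: none
Why: Oxoammonium (TEMPO) oxidation of the primary alcohol stops at the aldehyde and leaves the lactone and the C8 stereocentre untouched.

Step 2
Reactants: 2 (S)-5-oxooxolane-2-carbaldehyde
Product: 3 (S)-5-vinyloxolan-2-one
Conditions: Ph3PCH3Br, KN(SiMe3)2, THF, −78 → 0 °C
Reagents that add atoms: methyltriphenylphosphonium bromide, C[P+](c1ccccc1)(c1ccccc1)c1ccccc1.[Br-]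
Why: Wittig methylenation with the non-stabilised ylide at low temperature turns the aldehyde into a vinyl group (a neutral mask for the later C7 aldehyde) faster than C8 epimerises or the lactone is attacked.

Step 3
Reactants: 3 (S)-5-vinyloxolan-2-one; 4 cyclopent-2-en-1-one; 5 formaldehyde (monomeric, cracked from paraformaldehyde)
Product: 8 (5S)-3-{3-oxo-2-[(triethylsilyloxy)methyl]cyclopentyl}-5-vinyloxolan-2-one (cyclopentanone 2,3-trans; lactone 3,5-trans), via silyl ketene acetal 6 (not isolated), via silyl enol ether 7 (not isolated)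
Conditions: LiN(i-Pr)2, THF, −78 °C; Et3SiCl; then 4, Et3SiOSO2CF3 (5 mol%), CH2Cl2, −78 °C; then 5 (gas), −78 → −40 °C
Reagents that add atoms: chlorotriethylsilane, CC[Si](Cl)(CC)CC
Why: Mukaiyama–Michael addition of the silyl ketene acetal anti to the vinyl group, then silyl-transfer Mukaiyama aldol reaction with formaldehyde anti to the new C1 substituent, gives the 2,3-trans ketone; C8 controls C10 and C1, and C1, C5 and C10 are all erased again in step 13.

Step 4
Reactants: 8 (5S)-3-{3-oxo-2-[(triethylsilyloxy)methyl]cyclopentyl}-5-vinyloxolan-2-one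
Product: 9 (5S)-3-{4-[(triethylsilyloxy)methyl]-1-oxaspiro[2.4]heptan-5-yl}-5-vinyloxolan-2-one (epoxide O cis to the CH2OSiEt3 group)
Conditions: Me3S+ I−, KN(SiMe3)2, THF, −10 °C
Reagents that add atoms: trimethylsulfonium iodide, C[S+](C)C.[I-]
Why: Corey–Chaykovsky epoxidation; irreversible methylene transfer to the ketone face anti to the adjacent C5 substituent puts the epoxide oxygen cis to that substituent, which later fixes the C4=C5 geometry.

Step 5
Reactants: 9 (5S)-3-{4-[(triethylsilyloxy)methyl]-1-oxaspiro[2.4]heptan-5-yl}-5-vinyloxolan-2-one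
Product: 10 (4S)-4-hydroxy-N-methoxy-N-methyl-2-{4-[(triethylsilyloxy)methyl]-1-oxaspiro[2.4]heptan-5-yl}hex-5-enamide
Conditions: MeNH(OMe)·HCl, i-PrMgCl, THF, −20 °C
Reagents that add atoms: N,O-dimethylhydroxylamine hydrochloride, CNOC.Cl
Why: Weinreb aminolysis of the γ-lactone by the magnesium amide opens the ring to a masked C14 aldehyde and frees C8–OH without touching the hindered 2,2-disubstituted epoxide.

Step 6
Reactants: 10 (4S)-4-hydroxy-N-methoxy-N-methyl-2-{4-[(triethylsilyloxy)methyl]-1-oxaspiro[2.4]heptan-5-yl}hex-5-enamide; 11 3-methylbutanoyl chloride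
Product: 12 (3S)-6-[methoxy(methyl)amino]-6-oxo-5-{4-[(triethylsilyloxy)methyl]-1-oxaspiro[2.4]heptan-5-yl}hex-1-en-3-yl 3-methylbutanoate
Conditions: pyridine, DMAP (cat.), CH2Cl2, 0 °C
Reagents that add atoms: none
Why: DMAP-catalysed acylation of the only free hydroxyl installs the isovalerate with retention at C8.

Step 7
Reactants: 12 (3S)-6-[methoxy(methyl)amino]-6-oxo-5-{4-[(triethylsilyloxy)methyl]-1-oxaspiro[2.4]heptan-5-yl}hex-1-en-3-yl 3-methylbutanoate
Product: 13 (2S)-5-[methoxy(methyl)amino]-1,5-dioxo-4-{4-[(triethylsilyloxy)methyl]-1-oxaspiro[2.4]heptan-5-yl}pentan-2-yl 3-methylbutanoate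
Conditions: O3, CH2Cl2, −78 °C; then PPh3
Reagents that add atoms: ozone, O=[O+][O-]
Why: Ozonolysis with reductive work-up cleaves the only C=C bond and reveals the C7 aldehyde under neutral conditions that spare the epoxide, silyl ether and Weinreb amide.

Step 8
Reactants: 13 (2S)-5-[methoxy(methyl)amino]-1,5-dioxo-4-{4-[(triethylsilyloxy)methyl]-1-oxaspiro[2.4]heptan-5-yl}pentan-2-yl 3-methylbutanoate; 14 methyl acrylate
Product: 15 methyl (4S)-3-hydroxy-7-[methoxy(methyl)amino]-2-methylidene-4-(3-methylbutanoyloxy)-7-oxo-6-{4-[(triethylsilyloxy)methyl]-1-oxaspiro[2.4]heptan-5-yl}heptanoate (both C3 epimers)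
Conditions: 14 (excess, neat), DABCO (30 mol%), 23 °C
Reagents that add atoms: none
Why: Morita–Baylis–Hillman reaction; the α-acyloxy aldehyde is an activated acceptor, and the new carbinol centre is destroyed in step 9, so its configuration does not matter.

Step 9
Reactants: 15 methyl (4S)-3-hydroxy-7-[methoxy(methyl)amino]-2-methylidene-4-(3-methylbutanoyloxy)-7-oxo-6-{4-[(triethylsilyloxy)methyl]-1-oxaspiro[2.4]heptan-5-yl}heptanoate
Product: 16 methyl (2Z,4S)-2-(bromomethyl)-7-[methoxy(methyl)amino]-4-(3-methylbutanoyloxy)-7-oxo-6-{4-[(triethylsilyloxy)methyl]-1-oxaspiro[2.4]heptan-5-yl}hept-2-enoate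
Conditions: NBS, Me2S, CH2Cl2, 0 → 23 °C
Reagents that add atoms: N-bromosuccinimide, O=C1CCC(=O)N1Br
Why: Corey–Kim-type activation of the allylic alcohol and SN2′ return of bromide gives the more stable 2-(bromomethyl)enoate (ester trans to the C8 chain) under near-neutral conditions.

Step 10
Reactants: 16 methyl (2Z,4S)-2-(bromomethyl)-7-[methoxy(methyl)amino]-4-(3-methylbutanoyloxy)-7-oxo-6-{4-[(triethylsilyloxy)methyl]-1-oxaspiro[2.4]heptan-5-yl}hept-2-enoate
Product: 17 methyl (2Z,4S)-2-(bromomethyl)-6-(4-formyl-1-oxaspiro[2.4]heptan-5-yl)-7-[methoxy(methyl)amino]-4-(3-methylbutanoyloxy)-7-oxohept-2-enoate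
Conditions: (COCl)2, DMSO, CH2Cl2, −78 → −40 °C; then Et3N
Reagents that add atoms: none
Why: Swern conditions cleave and oxidise a primary triethylsilyl ether in one operation, giving the C6 aldehyde without acid or fluoride that would endanger the epoxide and the allylic bromide.

Step 11
Reactants: 17 methyl (2Z,4S)-2-(bromomethyl)-6-(4-formyl-1-oxaspiro[2.4]heptan-5-yl)-7-[methoxy(methyl)amino]-4-(3-methylbutanoyloxy)-7-oxohept-2-enoate
Product: 19 tricyclic lactone amide (4,15-epoxy-8-isovaleryloxy-guaian-6,12-olide type, C10 bearing C(=O)N(OMe)Me; H6/H7 cis, C11 trans to O8, cyclopentane trans-fused, epoxide O on the face of C6), via hydroxy ester 18 (not isolated)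
Conditions: In powder, THF/H2O (3:1), 23 °C, 5 mM; then 2-hydroxypyridine (cat.), PhMe, 60 °C
Reagents that add atoms: none
Why: Intramolecular indium Barbier allylation through a Zimmerman–Traxler chair (γ-attack of the 2-(methoxycarbonyl)allylindium) closes the seven-membered ring and sets C6 and C7: the syn mode gives the cis γ-hydroxy ester that lactonises, and the C8 ester sits pseudo-equatorial so C11 ends trans to O8.

Step 12
Reactants: 19 tricyclic lactone amide
Product: 20 tricyclic lactone aldehyde (same skeleton and configuration, C10 bearing CHO)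
Conditions: Cp2Zr(H)Cl (1.3 equiv), THF, 0 → 23 °C
Reagents that add atoms: none
Why: Reduction of the Weinreb amide by Cp2Zr(H)Cl stops at the aldehyde and is faster than attack on the esters, the lactone or the electron-poor 1,1-disubstituted alkene.

Step 13
Reactants: 20 tricyclic lactone aldehyde
Product: 23 (6S,7R,8S)-15-hydroxy-8-(3-methylbutanoyloxy)-14-oxogermacra-1(10),4,11(13)-trien-12,6-olide (1(10)E,4E by CIP, both ring alkenes cis within the ring), via enamine 21 (not isolated), via unsaturated iminium benzoate 22 (not isolated)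
Conditions: pyrrolidine (20 mol%), PhCO2H (20 mol%), (CF3)2CHOH/CH2Cl2 (1:4), 23 °C; then H2O
Reagents that add atoms: water, O
Why: Proposed new method: an amine-catalysed, enamine-triggered Grob-type 1,4-fragmentation with an epoxide as leaving group — in enamine 21 the C10 π-donor lies parallel to the C1–C5 σ-bond, which is antiperiplanar to the hydrogen-bond-activated C4–O bond, so electron flow N→C14=C10→C10=C1, C1–C5→C5=C4, C4–O opens the cyclopentane into the ten-membered ring, driven by epoxide strain; C4=C5 is set stereospecifically (epoxide O cis to C6 gives C3 cis to C6), the enal reaches its more stable geometry (CHO trans to C2) by iminium–dienamine equilibration of 22, C6, C7 and C8 are untouched and hydrolysis frees C15–OH; the closest known reactions are the base-mediated enolate-assisted 1,4-fragmentation of γ-sulfonyloxy aldehydes and the alkoxide-driven epoxy-alcohol Grob fragmentation.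

**Compound list**
1 | (S)-5-(hydroxymethyl)oxolan-2-one | OC[C@@H]1CCC(=O)O1 | starting material
2 | (S)-5-oxooxolane-2-carbaldehyde | O=C[C@@H]1CCC(=O)O1 | intermediate
3 | (S)-5-vinyloxolan-2-one | C=C[C@@H]1CCC(=O)O1 | intermediate
4 | cyclopent-2-en-1-one | O=C1C=CCC1 | starting material
5 | formaldehyde | C=O | starting material
6 | triethyl{[(5S)-5-vinyl-4,5-dihydrofuran-2-yl]oxy}silane (silyl ketene acetal) | C=C[C@@H]1CC=C(O[Si](CC)(CC)CC)O1 | intermediate
7 | (5S)-3-[3-(triethylsilyloxy)cyclopent-2-en-1-yl]-5-vinyloxolan-2-one (lactone 3,5-trans) | CC[Si](CC)(CC)OC1=C[C@H](CC1)[C@@H]2C[C@@H](C=C)OC2=O | intermediate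
8 | (5S)-3-{3-oxo-2-[(triethylsilyloxy)methyl]cyclopentyl}-5-vinyloxolan-2-one (ketone 2,3-trans, lactone 3,5-trans) | CC[Si](CC)(CC)OC[C@H]1C(=O)CC[C@@H]1[C@@H]2C[C@@H](C=C)OC2=O | intermediate
9 | (5S)-3-{4-[(triethylsilyloxy)methyl]-1-oxaspiro[2.4]heptan-5-yl}-5-vinyloxolan-2-one (epoxide O cis to CH2OSiEt3) | CC[Si](CC)(CC)OC[C@H]1[C@]2(CO2)CC[C@@H]1[C@@H]3C[C@@H](C=C)OC3=O | intermediate
10 | (4S)-4-hydroxy-N-methoxy-N-methyl-2-{4-[(triethylsilyloxy)methyl]-1-oxaspiro[2.4]heptan-5-yl}hex-5-enamide | CC[Si](CC)(CC)OC[C@H]1[C@]2(CO2)CC[C@@H]1[C@H](C[C@H](O)C=C)C(=O)N(C)OC | intermediate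
11 | 3-methylbutanoyl chloride | CC(C)CC(Cl)=O | starting material
12 | (3S)-6-[methoxy(methyl)amino]-6-oxo-5-{4-[(triethylsilyloxy)methyl]-1-oxaspiro[2.4]heptan-5-yl}hex-1-en-3-yl 3-methylbutanoate | CC[Si](CC)(CC)OC[C@H]1[C@]2(CO2)CC[C@@H]1[C@H](C[C@H](OC(=O)CC(C)C)C=C)C(=O)N(C)OC | intermediate
13 | (2S)-5-[methoxy(methyl)amino]-1,5-dioxo-4-{4-[(triethylsilyloxy)methyl]-1-oxaspiro[2.4]heptan-5-yl}pentan-2-yl 3-methylbutanoate | CC[Si](CC)(CC)OC[C@H]1[C@]2(CO2)CC[C@@H]1[C@H](C[C@H](OC(=O)CC(C)C)C=O)C(=O)N(C)OC | intermediate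
14 | methyl acrylate | C=CC(=O)OC | starting material
15 | methyl (4S)-3-hydroxy-7-[methoxy(methyl)amino]-2-methylidene-4-(3-methylbutanoyloxy)-7-oxo-6-{4-[(triethylsilyloxy)methyl]-1-oxaspiro[2.4]heptan-5-yl}heptanoate (C3 epimers) | CC[Si](CC)(CC)OC[C@H]1[C@]2(CO2)CC[C@@H]1[C@H](C[C@H](OC(=O)CC(C)C)C(O)C(=C)C(=O)OC)C(=O)N(C)OC | intermediate
16 | methyl (2Z,4S)-2-(bromomethyl)-7-[methoxy(methyl)amino]-4-(3-methylbutanoyloxy)-7-oxo-6-{4-[(triethylsilyloxy)methyl]-1-oxaspiro[2.4]heptan-5-yl}hept-2-enoate | CC[Si](CC)(CC)OC[C@H]1[C@]2(CO2)CC[C@@H]1[C@H](C[C@H](OC(=O)CC(C)C)/C=C(\CBr)C(=O)OC)C(=O)N(C)OC | intermediate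
17 | methyl (2Z,4S)-2-(bromomethyl)-6-(4-formyl-1-oxaspiro[2.4]heptan-5-yl)-7-[methoxy(methyl)amino]-4-(3-methylbutanoyloxy)-7-oxohept-2-enoate | O=C[C@H]1[C@]2(CO2)CC[C@@H]1[C@H](C[C@H](OC(=O)CC(C)C)/C=C(\CBr)C(=O)OC)C(=O)N(C)OC | intermediate
18 | bicyclic hydroxy ester: methyl 2-(C7)-acrylate on the seven-membered ring, C6–OH cis to C11, C8 isovalerate trans to C11, spiro-epoxide, C10 Weinreb amide | COC(=O)C(=C)[C@H]1[C@@H](O)[C@H]2[C@]3(CO3)CC[C@@H]2[C@@H](C(=O)N(C)OC)C[C@@H]1OC(=O)CC(C)C | intermediate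
19 | tricyclic lactone amide (H5, H6, H7, H10 on one face; H1, H8 on the other; epoxide O on the face of C6) | C=C1C(=O)O[C@H]2[C@H]3[C@]4(CO4)CC[C@@H]3[C@@H](C(=O)N(C)OC)C[C@H](OC(=O)CC(C)C)[C@@H]12 | intermediate
20 | tricyclic lactone aldehyde (configuration as 19, CHO on C10) | C=C1C(=O)O[C@H]2[C@H]3[C@]4(CO4)CC[C@@H]3[C@@H](C=O)C[C@H](OC(=O)CC(C)C)[C@@H]12 | intermediate
21 | pyrrolidine enamine of 20 (C14=C10) | C=C1C(=O)O[C@H]2[C@H]3[C@]4(CO4)CC[C@@H]3C(=CN5CCCC5)C[C@H](OC(=O)CC(C)C)[C@@H]12 | intermediate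
22 | ring-expanded α,β-unsaturated pyrrolidinium benzoate | C=C1C(=O)O[C@H]2/C=C(/CO)CC/C=C(/C=[N+]3CCCC3)C[C@H](OC(=O)CC(C)C)[C@@H]12.[O-]C(=O)c1ccccc1 | intermediate
23 | (6S,7R,8S)-15-hydroxy-8-(3-methylbutanoyloxy)-14-oxogermacra-1(10)E,4E,11(13)-trien-12,6-olide (CNP0345200.9) | C=C1C(=O)O[C@H]2/C=C(/CO)CC/C=C(/C=O)C[C@H](OC(=O)CC(C)C)[C@@H]12 | target

**Total step count:** 13. **Longest linear sequence:** 13 steps (1 → 23).

**Three steps most likely to fail**

Step 11 (Barbier ring closure). Risks are 1,4-elimination of the isovalerate from the allylindium and the wrong facial sense at C6/C7, which also depends on the C1/C5 configuration from step 3. The fallback sets out from 15 and comes back at 19. Alcohol 15 is acetylated (Ac2O, DMAP, pyridine) to the acetate F1. CuCl/Xantphos/NaOt-Bu-catalysed SN2′ borylation with B2pin2 gives the 2-(methoxycarbonyl)allylboronate F2, with the C8 chain cis to CH2B. Swern oxidation of the silyl ether gives the aldehyde boronate F3. Heating F3 (PhMe, 80 °C, 5 mM) effects intramolecular allylboration through a closed chair transition state; no free carbanion is formed, so the isovalerate cannot eliminate. Work-up gives hydroxy ester 18, which lactonises to 19.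

Step 12 (amide to aldehyde beside the α-methylene lactone). The risk is competing hydrozirconation or conjugate reduction of the exocyclic alkene. The fallback sets out from 19 and comes back at 20. The alkene is masked by conjugate addition of Me2NH (THF, 0 °C) to give the amino lactone amide F4. Cp2Zr(H)Cl then reduces only the Weinreb amide to give the amino lactone aldehyde F5. MeI gives the ammonium iodide F6, and aqueous NaHCO3 eliminates trimethylamine to restore the α-methylene lactone in 20.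

Step 13 (the new ring expansion). Risks are enamine or amine addition to the α-methylene lactone, acid-induced epoxide isomerisation, and too weak a push–pull.

**Further compounds**
F1 | step 11 | acetate of 15 (C3 epimers) | CC[Si](CC)(CC)OC[C@H]1[C@]2(CO2)CC[C@@H]1[C@H](C[C@H](OC(=O)CC(C)C)C(OC(C)=O)C(=C)C(=O)OC)C(=O)N(C)OC
F2 | step 11 | methyl (2E,4S)-2-[(pinacolboryl)methyl]-7-[methoxy(methyl)amino]-4-(3-methylbutanoyloxy)-7-oxo-6-{4-[(triethylsilyloxy)methyl]-1-oxaspiro[2.4]heptan-5-yl}hept-2-enoate | CC[Si](CC)(CC)OC[C@H]1[C@]2(CO2)CC[C@@H]1[C@H](C[C@H](OC(=O)CC(C)C)/C=C(\CB3OC(C)(C)C(C)(C)O3)C(=O)OC)C(=O)N(C)OC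
F3 | step 11 | corresponding 4-formyl-1-oxaspiro[2.4]heptan-5-yl allylboronate | O=C[C@H]1[C@]2(CO2)CC[C@@H]1[C@H](C[C@H](OC(=O)CC(C)C)/C=C(\CB3OC(C)(C)C(C)(C)O3)C(=O)OC)C(=O)N(C)OC
F4 | step 12 | dimethylamine adduct of 19 (C11 epimers) | CN(C)CC1C(=O)O[C@H]2[C@H]3[C@]4(CO4)CC[C@@H]3[C@@H](C(=O)N(C)OC)C[C@H](OC(=O)CC(C)C)[C@@H]12
F5 | step 12 | dimethylamine adduct of 20 | CN(C)CC1C(=O)O[C@H]2[C@H]3[C@]4(CO4)CC[C@@H]3[C@@H](C=O)C[C@H](OC(=O)CC(C)C)[C@@H]12
F6 | step 12 | trimethylammonium iodide of F5 | C[N+](C)(C)CC1C(=O)O[C@H]2[C@H]3[C@]4(CO4)CC[C@@H]3[C@@H](C=O)C[C@H](OC(=O)CC(C)C)[C@@H]12.[I-]
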